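The C4–C5 bond (numbering below) is the ring-fusion bond shared by cyclopentanone ring A and cyclohexanol ring B, between the angular-methyl quaternary carbon and the neighbouring methine; everything rests on disconnecting it. A late intramolecular Pauson–Khand reaction of a 1,7-enyne forms this bond, closes rings A and B in one operation, brings in C2 as CO and sets the C4 stereocentre. It exploits the fact that C7 and C8 of the preformed ring C hold the 2-methylallyl and 4-methylpent-2-ynyl arms trans-diequatorially. The precursor is a cyclopentane-fused epoxycyclooctenol bearing these two arms on adjacent carbons. One hydroxyl-directed hydrogenation then sets C1 and C5.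

Key step: step 18

Atom labels used in the explanations (target):
- Ring A: C1(i-Pr)–C2(=O)–C3H2–C4(CH3)–C5H.
- Ring B: C4–C6H2–C7H–C8(OH)–C9H2–C5.
- Ring C: C7–C10H(CH3)–C11H2–C12H2–C13H–C14–C15(CH3)–C8.
- Ring D: C13–C16H(CH3)–C17H2–C18H2–C14.
- The epoxide oxygen bridges C14 and C15.

Remark: in the target the isopropyl group at C1 is cis to the C4 methyl group (H-1 and H-5 cis), so C1 is set by kinetic hydrogen delivery in the last step and is not exposed to base afterwards.
Remark: (+)-limonene oxide 1 and (S)-β-methyl-γ-butyrolactone 7 are taken as commercially available.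

Step 1
Reactants: 1 (+)-limonene oxide
Product: 2 (3R)-6-oxo-3-(prop-1-en-2-yl)heptanal
Conditions: H5IO6, THF/H2O, 0 °C to rt
Reagents that add atoms: water, O
Why: Periodic acid should open the trisubstituted epoxide to the diol and cleave it at once (glycol cleavage), leaving the isopropenyl group and the stereocentre untouched.

Step 2
Reactants: 2 (3R)-6-oxo-3-(prop-1-en-2-yl)heptanal
Product: 3 (5S)-2-methyl-5-(prop-1-en-2-yl)cyclopent-1-ene-1-carbaldehyde
Conditions: piperidine (cat.), AcOH (cat.), toluene, 80 °C
Reagents that add atoms: none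
Why: Amine/acid-catalysed intramolecular aldol condensation of the aldehyde α-carbon onto the methyl ketone should give the five-membered enal, and the stereocentre is not enolisable.

Step 3
Reactants: 3 (5S)-2-methyl-5-(prop-1-en-2-yl)cyclopent-1-ene-1-carbaldehyde
Product: 5 (5R)-5-acetyl-2-methylcyclopent-1-ene-1-carbaldehyde, via trioxolane ozonide 4 (not isolated)
Conditions: O3 (1 equiv), CH2Cl2, −78 °C; then Me2S, −78 °C to rt
Reagents that add atoms: ozone, [O-][O+]=O
Why: Ozonolysis should be chemoselective for the electron-rich 1,1-disubstituted alkene over the deactivated tetrasubstituted enal alkene, and reductive work-up gives the methyl ketone.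

Step 4
Reactants: 5 (5R)-5-acetyl-2-methylcyclopent-1-ene-1-carbaldehyde
Product: 6 (1S,2R,5S)-2-acetyl-5-methylcyclopentane-1-carbaldehyde (all-cis)
Conditions: H2 (4 bar), 10% Pd/C, EtOAc, rt; used crude
Reagents that add atoms: none
Why: Heterogeneous syn-hydrogenation should deliver both hydrogens to the face opposite the acetyl group on the neighbouring sp3 carbon, so formyl, methyl and acetyl end up all-cis (the cis relation of formyl and methyl follows from syn addition alone), which sets C13 and C16.

Step 5
Reactants: 7 (S)-4-methyldihydrofuran-2(3H)-one; 8 3-bromo-2-methylprop-1-ene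
Product: 10 (3S,4S)-4-methyl-3-(2-methylprop-2-en-1-yl)dihydrofuran-2(3H)-one (trans), via lithium enolate 9 (not isolated)
Conditions: LiN(i-Pr)2, THF, −78 °C; then 8, −78 to −30 °C
Reagents that add atoms: 3-bromo-2-methylprop-1-ene (8), CC(=C)CBr
Why: Alkylation of the γ-butyrolactone enolate with the allylic bromide should occur anti to the ring methyl group and give the trans lactone (1,2-induction in enolate alkylation).

Step 6
Reactants: 10 (3S,4S)-4-methyl-3-(2-methylprop-2-en-1-yl)dihydrofuran-2(3H)-one
Product: 12 (3R,4S)-4-methyl-3-(2-methylprop-2-en-1-yl)dihydrofuran-2(3H)-one (cis), via lithium enolate 11 (not isolated)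
Conditions: LiN(i-Pr)2, THF, −78 °C; then 2,6-di-tert-butyl-4-methylphenol, −78 °C
Reagents that add atoms: none
Why: Kinetic protonation of the re-formed enolate by a bulky phenol should occur on the face anti to the ring methyl group, so the 2-methylallyl group ends up cis to it (sets C7 relative to C10); recovered 10 is recycled.

Step 7
Reactants: 12 (3R,4S)-4-methyl-3-(2-methylprop-2-en-1-yl)dihydrofuran-2(3H)-one
Product: 13 (2R,3S)-4-hydroxy-N-methoxy-N,3-dimethyl-2-(2-methylprop-2-en-1-yl)butanamide
Conditions: MeNH(OMe)·HCl, i-PrMgCl, THF, −20 °C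
Reagents that add atoms: N,O-dimethylhydroxylamine hydrochloride, CNOC.Cl
Why: Aminolysis of the lactone by the magnesium amide (Weinreb amide formation) should open the ring at the acyl carbon without touching either stereocentre.

Step 8
Reactants: 13 (2R,3S)-4-hydroxy-N-methoxy-N,3-dimethyl-2-(2-methylprop-2-en-1-yl)butanamide
Product: 14 (2R,3S)-4-iodo-N-methoxy-N,3-dimethyl-2-(2-methylprop-2-en-1-yl)butanamide
Conditions: I2, PPh3, imidazole, CH2Cl2, 0 °C
Reagents that add atoms: iodine, II
Why: Appel-type iodination of the primary alcohol at 0 °C should outrun relactonisation.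

Step 9
Reactants: 14 (2R,3S)-4-iodo-N-methoxy-N,3-dimethyl-2-(2-methylprop-2-en-1-yl)butanamide
Product: 15 [(2S,3R)-4-[methoxy(methyl)amino]-2-methyl-3-(2-methylprop-2-en-1-yl)-4-oxobutyl]triphenylphosphonium iodide
Conditions: PPh3, MeCN, 70 °C
Reagents that add atoms: triphenylphosphine, c1ccc(cc1)P(c1ccccc1)c1ccccc1
Why: SN2 quaternisation of triphenylphosphine by the primary iodide should give the Wittig salt; the moderate temperature limits O-alkylation by the amide.

Step 10
Reactants: 15 phosphonium iodide; 6 (1S,2R,5S)-2-acetyl-5-methylcyclopentane-1-carbaldehyde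
Product: 17 (2R,3R,4Z)-5-[(1R,2R,5S)-2-acetyl-5-methylcyclopentyl]-N-methoxy-N,3-dimethyl-2-(2-methylprop-2-en-1-yl)pent-4-enamide, via phosphonium ylide 16 (not isolated)
Conditions: NaN(SiMe3)2, THF, −78 °C; then 6, −78 °C to rt
Reagents that add atoms: none
Why: Wittig olefination with the non-stabilised ylide at low temperature should give the (Z)-C11=C12 alkene through the kinetic cis-oxaphosphetane, react at the aldehyde in preference to the methyl ketone and leave the aldehyde α-centre unepimerised.

Step 11
Reactants: 17 keto Weinreb amide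
Product: 19 terminal enol triflate of 17 (CH2=C(OSO2CF3)– in place of the acetyl group), via potassium enolate 18 (not isolated)
Conditions: KN(SiMe3)2, THF, −78 °C; then PhN(SO2CF3)2, −78 to 0 °C
Reagents that add atoms: N-phenyl-bis(trifluoromethanesulfonimide), FC(F)(F)S(=O)(=O)N(c1ccccc1)S(=O)(=O)C(F)(F)F
Why: Kinetic deprotonation of the methyl ketone at the methyl group by the hindered amide and O-sulfonylation should give the 1,1-disubstituted enol triflate, the amide α-proton being far less acidic.

Step 12
Reactants: 19 enol triflate Weinreb amide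
Product: 20 enol triflate aldehyde (CHO in place of the Weinreb amide of 19)
Conditions: i-Bu2AlH, THF, −78 °C; aqueous Rochelle salt
Reagents that add atoms: none
Why: Reduction of the Weinreb amide should stop at the chelated tetrahedral intermediate that releases the aldehyde only on work-up, and the enol triflate and alkenes are inert at −78 °C.

Step 13
Reactants: 20 enol triflate aldehyde
Product: 21 cis-fused bicyclo[6.3.0]undecenol (C8 alcohol as both epimers; exocyclic methylene on C15)
Conditions: CrCl2 (10 equiv), NiCl2 (1 mol %), DMF, rt, 2 mM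
Reagents that add atoms: none
Why: Intramolecular Nozaki–Hiyama–Kishi reaction (nickel-catalysed activation of the alkenyl triflate, transfer to chromium and aldehyde-selective addition) should close eight-membered ring C by the C8–C15 bond at high dilution, helped by the cis ring D substituents and the (Z)-alkene; the carbinol configuration is irrelevant because it is oxidised next.

Step 14
Reactants: 21 bicyclic allylic alcohol
Product: 22 α-methylene ketone (C8 ketone with exocyclic methylene on C15)
Conditions: Dess–Martin periodinane, NaHCO3, CH2Cl2, 0 °C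
Reagents that add atoms: none
Why: Buffered Dess–Martin oxidation of the secondary allylic alcohol should give the enone without epimerising C7.

Step 15
Reactants: 22 α-methylene ketone
Product: 25 ring C enone (C8 ketone conjugated with the tetrasubstituted C14=C15 alkene), via lithium enolate 23 (not isolated), via silyl enol ether 24 (not isolated)
Conditions: LiBH(s-Bu)3, THF, −78 °C; Me3SiCl, Et3N, −78 to 0 °C; then Pd(OAc)2, MeCN, rt
Reagents that add atoms: none
Why: Conjugate hydride addition to the β-unsubstituted enone should give the C8–C15 enolate regiospecifically, and Saegusa–Ito oxidation of its silyl enol ether removes the ring-fusion hydrogen at C14 by β-hydride elimination, moving the alkene into ring C; any exocyclic isomer formed is 22 and is recycled.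

Step 16
Reactants: 25 ring C enone; 26 4-methylpent-2-yne
Product: 29 tertiary homopropargylic alcohol (C8 bearing OH and the 4-methylpent-2-ynyl group), via propargyllithium 27 (not isolated), via allenyltitanate 28 (not isolated)
Conditions: 26, n-BuLi, TMEDA, Et2O, −20 to 0 °C; Ti(Oi-Pr)4, THF, −78 °C; then 25, −78 to −20 °C
Reagents that add atoms: 4-methylpent-2-yne (26), CC#CC(C)C
Why: The allenyltitanium reagent should add 1,2 through a cyclic SE2′ transition state at its CH2 terminus, approaching the ketone on the face opposite the C7 2-methylallyl and C10 methyl groups, which sets C8.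

Step 17
Reactants: 29 tertiary homopropargylic alcohol
Product: 30 epoxy alcohol (C14–C15 epoxide syn to the C8 hydroxyl)
Conditions: VO(acac)2 (5 mol %), t-BuOOH, CH2Cl2, 0 °C to rt
Reagents that add atoms: tert-butyl hydroperoxide, CC(C)(C)OO
Why: Vanadium-catalysed hydroxyl-directed epoxidation should deliver oxygen to the tetrasubstituted allylic alkene syn to the tertiary hydroxyl (cis selectivity of medium-ring allylic alcohols) and anti to the ring D methyl group, setting C14 and C15, while the remote isolated alkenes react much more slowly.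

Step 18
Reactants: 30 epoxy alcohol (1,7-enyne)
Product: 32 tetracyclic cyclopentenone (rings A and B closed; C1=C5 enone; C11=C12 alkene), via hexacarbonyldicobalt alkyne complex 31 (not isolated)
Conditions: Co2(CO)8 (1.1 equiv), CH2Cl2, rt; then N-methylmorpholine N-oxide, CH2Cl2, 0 °C to rt
Reagents that add atoms: dicobalt octacarbonyl, O=C=[Co](=C=O)(=C=O)(=C=O)[Co](=C=O)(=C=O)(=C=O)=C=O
Why: Complex 31 loses a CO ligand on oxidation by the N-oxide, the 2-methylallyl alkene coordinates and inserts into a cobalt–carbon bond to form the C4–C5 bond, and CO insertion with reductive elimination forms C2–C3 and C1–C2 and releases the cyclopentenone. The closest known reaction type is the intramolecular Pauson–Khand reaction of a 1,7-enyne with an internal alkyne and a 1,1-disubstituted alkene, a known entry to angularly methylated hydrindenones. Ring B closes by 6-exo insertion (C4–C5) through a chair-like cobaltacycle and ring A by the [2+2+1] union of C1/C5 (alkyne), C3/C4 (alkene) and C2 (CO). The new stereocentre C4 is controlled by the trans-diequatorial C7–C10 and C8–C15 bonds of ring C, which lock the chair so that C3 lies equatorial and the methyl group axial, syn to H-7 and anti to the C8 hydroxyl. The step needs chemoselectivity for the 2-methylallyl alkene over the ring C cis-alkene and survival of the epoxy alcohol; insertion of the ring alkene would give a strained bridged bicycle, and the N-oxide conditions at room temperature are mild.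

Step 19
Reactants: 32 tetracyclic cyclopentenone
Product: 33 CNP0332295.1 (target)
Conditions: H2 (50 bar), [Ir(cod)(PCy3)(py)]PF6 (20 mol %), CH2Cl2, rt
Reagents that add atoms: none
Why: Hydroxyl-directed hydrogenation by the cationic iridium catalyst bound to the axial C8 hydroxyl should add H2 syn to the face of the tetrasubstituted enone opposite the C4 methyl group, setting H-5 trans to that methyl and H-1 cis to H-5 under neutral conditions, and it also saturates the C11=C12 alkene.

Compound list
1 | (+)-limonene oxide, (4R)-1-methyl-4-(prop-1-en-2-yl)-7-oxabicyclo[4.1.0]heptane, cis/trans mixture | CC12CC[C@H](CC1O2)C(C)=C | starting material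
2 | (3R)-6-oxo-3-(prop-1-en-2-yl)heptanal | O=CC[C@@H](CCC(C)=O)C(C)=C | intermediate
3 | (5S)-2-methyl-5-(prop-1-en-2-yl)cyclopent-1-ene-1-carbaldehyde | O=CC1=C(C)CC[C@H]1C(C)=C | intermediate
4 | 1,2,4-trioxolane (ozonide) of the isopropenyl group of 3, not isolated | O=CC1=C(C)CC[C@H]1C1(C)OOCO1 | intermediate
5 | (5R)-5-acetyl-2-methylcyclopent-1-ene-1-carbaldehyde | O=CC1=C(C)CC[C@H]1C(C)=O | intermediate
6 | (1S,2R,5S)-2-acetyl-5-methylcyclopentane-1-carbaldehyde, all-cis | O=C[C@H]1[C@@H](C)CC[C@H]1C(C)=O | intermediate
7 | (S)-4-methyldihydrofuran-2(3H)-one | O=C1C[C@H](C)CO1 | starting material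
8 | 3-bromo-2-methylprop-1-ene | CC(=C)CBr | starting material
9 | lithium enolate of 7, not isolated | [Li+].[O-]C1=C[C@H](C)CO1 | intermediate
10 | (3S,4S)-4-methyl-3-(2-methylprop-2-en-1-yl)dihydrofuran-2(3H)-one, trans | O=C1[C@@H](CC(C)=C)[C@H](C)CO1 | intermediate
11 | lithium enolate of 10, not isolated | [Li+].[O-]C1=C(CC(C)=C)[C@H](C)CO1 | intermediate
12 | (3R,4S)-4-methyl-3-(2-methylprop-2-en-1-yl)dihydrofuran-2(3H)-one, cis | O=C1[C@H](CC(C)=C)[C@H](C)CO1 | intermediate
13 | (2R,3S)-4-hydroxy-N-methoxy-N,3-dimethyl-2-(2-methylprop-2-en-1-yl)butanamide | CON(C)C(=O)[C@H](CC(C)=C)[C@H](C)CO | intermediate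
14 | (2R,3S)-4-iodo-N-methoxy-N,3-dimethyl-2-(2-methylprop-2-en-1-yl)butanamide | CON(C)C(=O)[C@H](CC(C)=C)[C@H](C)CI | intermediate
15 | [(2S,3R)-4-[methoxy(methyl)amino]-2-methyl-3-(2-methylprop-2-en-1-yl)-4-oxobutyl]triphenylphosphonium iodide | CON(C)C(=O)[C@H](CC(C)=C)[C@H](C)C[P+](c1ccccc1)(c1ccccc1)c1ccccc1.[I-] | intermediate
16 | phosphonium ylide of 15, not isolated | CON(C)C(=O)[C@H](CC(C)=C)[C@H](C)C=P(c1ccccc1)(c1ccccc1)c1ccccc1 | intermediate
17 | (2R,3R,4Z)-5-[(1R,2R,5S)-2-acetyl-5-methylcyclopentyl]-N-methoxy-N,3-dimethyl-2-(2-methylprop-2-en-1-yl)pent-4-enamide | CON(C)C(=O)[C@H](CC(C)=C)[C@H](C)/C=C\[C@H]1[C@@H](C)CC[C@H]1C(C)=O | intermediate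
18 | potassium enolate of 17 (terminal, at the methyl ketone), not isolated | CON(C)C(=O)[C@H](CC(C)=C)[C@H](C)/C=C\[C@H]1[C@@H](C)CC[C@H]1C(=C)[O-].[K+] | intermediate
19 | terminal enol triflate of 17 (1-cyclopentylvinyl triflate; other centres and (Z)-alkene as in 17) | CON(C)C(=O)[C@H](CC(C)=C)[C@H](C)/C=C\[C@H]1[C@@H](C)CC[C@H]1C(=C)OS(=O)(=O)C(F)(F)F | intermediate
20 | aldehyde corresponding to 19 (CHO in place of the Weinreb amide) | O=C[C@H](CC(C)=C)[C@H](C)/C=C\[C@H]1[C@@H](C)CC[C@H]1C(=C)OS(=O)(=O)C(F)(F)F | intermediate
21 | cis-fused bicyclo[6.3.0]undecenol: C8 alcohol (both epimers), exocyclic methylene on C15, (Z)-C11=C12, C7 2-methylallyl, C10 methyl, ring D methyl cis to C12 | OC1[C@H](CC(C)=C)[C@H](C)/C=C\[C@H]2[C@@H](C)CC[C@H]2C1=C | intermediate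
22 | α-methylene ketone (C8 ketone of 21) | O=C1[C@H](CC(C)=C)[C@H](C)/C=C\[C@H]2[C@@H](C)CC[C@H]2C1=C | intermediate
23 | lithium enolate from conjugate reduction of 22, not isolated | [Li+].[O-]C=1[C@H](CC(C)=C)[C@H](C)/C=C\[C@H]2[C@@H](C)CC[C@H]2C=1C | intermediate
24 | trimethylsilyl enol ether of 23, not isolated | C[Si](C)(C)OC=1[C@H](CC(C)=C)[C@H](C)/C=C\[C@H]2[C@@H](C)CC[C@H]2C=1C | intermediate
25 | ring C enone: C8 ketone conjugated with tetrasubstituted C14=C15 (C15 methyl), (Z)-C11=C12 retained | O=C1[C@H](CC(C)=C)[C@H](C)/C=C\[C@H]2[C@@H](C)CCC2=C1C | intermediate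
26 | 4-methylpent-2-yne | CC#CC(C)C | starting material
27 | (4-methylpent-2-yn-1-yl)lithium, not isolated | [Li]CC#CC(C)C | intermediate
28 | lithium (4-methylpenta-1,2-dien-3-yl)tetraisopropoxytitanate, not isolated | [Li+].CC(C)C(=C=C)[Ti-](OC(C)C)(OC(C)C)(OC(C)C)OC(C)C | intermediate
29 | tertiary homopropargylic alcohol: 25 with OH and 4-methylpent-2-ynyl on C8 (alkynyl arm trans to the C7 2-methylallyl group) | O[C@]1(CC#CC(C)C)[C@H](CC(C)=C)[C@H](C)/C=C\[C@H]2[C@@H](C)CCC2=C1C | intermediate
30 | epoxy alcohol: C14–C15 epoxide of 29, oxygen syn to the C8 hydroxyl | O[C@]1(CC#CC(C)C)[C@H](CC(C)=C)[C@H](C)/C=C\[C@H]2[C@@H](C)CC[C@]23O[C@]13C | intermediate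
31 | hexacarbonyldicobalt complex of the alkyne of 30, not isolated | O[C@]1(CC23C4(C(C)C)[Co]2(=C=O)(=C=O)(=C=O)[Co]34(=C=O)(=C=O)=C=O)[C@H](CC(C)=C)[C@H](C)/C=C\[C@H]5[C@@H](C)CC[C@]56O[C@]16C | intermediate
32 | tetracyclic cyclopentenone: rings A–D and epoxide in place, C1=C5 enone with isopropyl on C1, (Z)-C11=C12 | CC(C)C1=C2C[C@@]3(O)[C@H](C[C@@]2(C)CC1=O)[C@H](C)/C=C\[C@H]4[C@@H](C)CC[C@]45O[C@]35C | intermediate
33 | CNP0332295.1 | CC(C)[C@H]1C(=O)C[C@]2(C)C[C@@H]3[C@H](C)CC[C@H]4[C@@H](C)CC[C@]45O[C@]5(C)[C@@]3(O)C[C@@H]12 | target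

Total step count: 19. Longest linear sequence: 15 steps (7 to 33: steps 5–9 and 10–19).

Steps most likely to fail

Step 18. The complexed alkyne may insert the hindered 1,1-disubstituted alkene too slowly, so that loss of the tertiary α-hydroxy epoxide by Lewis-acidic cobalt species competes. The fallback sets out from 29 and comes back at 32, running the annulation before the epoxide exists. Co2(CO)8 should convert 29 into its hexacarbonyldicobalt alkyne complex F1, which is used without isolation. N-oxide promotion of F1, or heating with a thioether promoter in 1,2-dichloroethane, should then give the tetracyclic cyclopentenone without epoxide F2, which still holds the C14=C15 alkene; that alkene cannot compete because it would need a four-membered ring. VO(acac)2/t-BuOOH then epoxidises F2 syn to the C8 hydroxyl, the electron-poor enone alkene being inert, to give 32.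

Step 16. Facial selectivity of the addition to the hindered, enolisable ring C ketone may be poor, or enolisation may win over addition. The fallback sets out from 25 and comes back at 30, installing the epoxide first and using it as the control element. Nucleophilic epoxidation with t-BuOOH and benzyltrimethylammonium hydroxide in THF should give the α,β-epoxy ketone F3, the hydroperoxide attacking C14 on the convex face anti to the ring D methyl group. Reagent 27 transmetalated with ZnBr2 should then add to F3 under chelation of carbonyl and epoxide oxygens, anti to the epoxide oxygen and anti to the C7 substituent, giving 30 directly.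

Step 13. Closure of the eight-membered ring may lose out to intermolecular coupling or to protonation of the alkenylchromium species. The fallback sets out from 19 and comes back at 21, replacing the alkenyl triflate/aldehyde coupling by a nickel-catalysed reductive alkyne–aldehyde cyclisation. Tetrabutylammonium fluoride in DMF should eliminate triflate from 19 to give the terminal alkyne Weinreb amide F4, and i-Bu2AlH at −78 °C should then reduce F4 to the ynal F5 without touching the alkyne. Ni(cod)2 with the bulky carbene 1,3-bis(2,6-diisopropylphenyl)imidazol-2-ylidene and Et3SiH should close ring C of F5 at the internal alkyne carbon, the bulky ligand favouring the exocyclic methylene, to give the triethylsilyl ether F6 of the allylic alcohol, and tetrabutylammonium fluoride should then cleave F6 to free 21.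

Further compounds
F1 | step 18 | hexacarbonyldicobalt alkyne complex of 29 | O[C@]1(CC23C4(C(C)C)[Co]2(=C=O)(=C=O)(=C=O)[Co]34(=C=O)(=C=O)=C=O)[C@H](CC(C)=C)[C@H](C)/C=C\[C@H]5[C@@H](C)CCC5=C1C
F2 | step 18 | tetracyclic cyclopentenone without epoxide (C14=C15 alkene retained) | CC(C)C1=C2C[C@@]3(O)[C@H](C[C@@]2(C)CC1=O)[C@H](C)/C=C\[C@H]4[C@@H](C)CCC4=C3C
F3 | step 16 | α,β-epoxy ketone (C14–C15 epoxide of 25) | O=C1[C@H](CC(C)=C)[C@H](C)/C=C\[C@H]2[C@@H](C)CC[C@]23O[C@]13C
F4 | step 13 | terminal alkyne Weinreb amide (ethynyl in place of the enol triflate of 19) | CON(C)C(=O)[C@H](CC(C)=C)[C@H](C)/C=C\[C@H]1[C@@H](C)CC[C@H]1C#C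
F5 | step 13 | ynal (aldehyde corresponding to F4) | O=C[C@H](CC(C)=C)[C@H](C)/C=C\[C@H]1[C@@H](C)CC[C@H]1C#C
F6 | step 13 | triethylsilyl ether of 21 | CC[Si](CC)(CC)OC1[C@H](CC(C)=C)[C@H](C)/C=C\[C@H]2[C@@H](C)CC[C@H]2C1=C
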